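The oxetan-2-one of the hymeglusin half is cut between its ring oxygen O1 and the chain-bearing ring carbon C4. Because the CH2OH at C3 and the chain at C4 are trans, this bond can be formed with inversion: Mitsunobu activation of the hydroxyl of an Evans syn-aldol acid lets the carboxylate close the four-membered ring and set C4 in one operation. The precursor is an open-chain syn 3-hydroxy-2-(silyloxymethyl) acid grown from a citronellal-derived dienoate aldehyde. The same aldehyde with the mirror-image auxiliary, the same lactonization and an acyl–oxygen ring opening give the anti (2S,3S) hydroxy ester half; esterification and one acidolysis complete the route.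

Key step: step 11

Remark: the open-chain half is built exactly as drawn, with a (2S,3S) diad that is the mirror image of the (3R,4R) lactone diad; tert-butyl but-2-ynoate and 3-[(tert-butyldimethylsilyl)oxy]propanoic acid are taken as catalogue chemicals.

Step 1
Reactants: 1 (R)-citronellal
Product: 2 (4R)-4,8-dimethylnon-7-en-1-yne
Conditions: dimethyl (1-diazo-2-oxopropyl)phosphonate, K2CO3, MeOH, 0 °C to rt
Reagents that add atoms: dimethyl (1-diazo-2-oxopropyl)phosphonate, CC(=O)C(=[N+]=[N-])P(=O)(OC)OC
Why: Ohira–Bestmann (Seyferth–Gilbert) homologation: the diazomethylphosphonate anion released by methanolysis olefinates the aldehyde and the diazoalkene loses N2 with a 1,2-hydride shift to the terminal alkyne, while the chiral-pool stereocentre is not at an enolisable position and is carried through unchanged.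

Step 2
Reactants: 2 (4R)-4,8-dimethylnon-7-en-1-yne
Product: 4 (1E,4R)-1-iodo-2,4,8-trimethylnona-1,7-diene, via alkenylalane 3 (not isolated)
Conditions: Me3Al, Cp2ZrCl2 (cat.), CH2Cl2, 0 °C to rt; then I2, THF, −30 to 0 °C
Reagents that add atoms: trimethylaluminium, C[Al](C)C; iodine, [I][I]
Why: Negishi zirconium-catalysed carboalumination adds methyl and aluminium syn across the terminal alkyne with methyl at the internal carbon, and iodinolysis of the carbon–aluminium bond with retention should give the E iodide, the unactivated trisubstituted alkene being inert.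

Step 3
Reactants: 5 tert-butyl but-2-ynoate
Product: 6 tert-butyl (2Z)-3-(4,4,5,5-tetramethyl-1,3,2-dioxaborolan-2-yl)but-2-enoate
Conditions: B2pin2, CuCl (cat.), Xantphos (cat.), NaOt-Bu (cat.), MeOH, THF, rt
Reagents that add atoms: bis(pinacolato)diboron, CC1(C)OB(OC1(C)C)B1OC(C)(C)C(C)(C)O1
Why: Copper-catalysed β-borylation of an ynoate: the borylcopper species adds syn with boron at the β-carbon and methanol protonates the alkenylcopper with retention, so boron ends trans to the ester.

Step 4
Reactants: 4 (1E,4R)-1-iodo-2,4,8-trimethylnona-1,7-diene; 6 tert-butyl (2Z)-3-(4,4,5,5-tetramethyl-1,3,2-dioxaborolan-2-yl)but-2-enoate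
Product: 7 tert-butyl (2E,4E,7R)-3,5,7,11-tetramethyldodeca-2,4,10-trienoate
Conditions: Pd(PPh3)4 (cat.), K3PO4, THF/H2O, 50 °C
Reagents that add atoms: none
Why: Suzuki–Miyaura coupling at zerovalent palladium proceeds with retention at both alkenyl carbons, which fixes the 2E,4E geometry of the dienoate.

Step 5
Reactants: 7 tert-butyl (2E,4E,7R)-3,5,7,11-tetramethyldodeca-2,4,10-trienoate
Product: 8 tert-butyl (2E,4E,7R,10E)-3,5,7-trimethyl-12-oxododeca-2,4,10-trienoate
Conditions: (E)-but-2-enal (excess), second-generation Hoveyda–Grubbs catalyst RuCl2(H2IMes)(=CH-C6H4-2-Oi-Pr) (cat.), CH2Cl2, 40 °C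
Reagents that add atoms: (E)-but-2-enal, C/C=C/C=O
Why: Olefin cross-metathesis exchanges the isopropylidene terminus for a formylmethylidene unit and should give the E enal under thermodynamic control, whereas the conjugated trisubstituted alkenes of the dienoate are too hindered and electron-poor to enter the catalytic cycle.

Step 6
Reactants: 8 tert-butyl (2E,4E,7R,10E)-3,5,7-trimethyl-12-oxododeca-2,4,10-trienoate
Product: 9 tert-butyl (2E,4E,7R)-3,5,7-trimethyl-12-oxododeca-2,4-dienoate
Conditions: Hantzsch ester (diethyl 2,6-dimethyl-1,4-dihydropyridine-3,5-dicarboxylate), Bn2NH·CF3CO2H (cat.), THF, rt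
Reagents that add atoms: none
Why: Organocatalytic transfer hydrogenation (iminium-ion conjugate reduction): only the enal condenses with the secondary ammonium salt, so hydride from the dihydropyridine goes to its β-carbon and the ester-conjugated diene is left alone.

Step 7
Reactants: 10 3-[(tert-butyldimethylsilyl)oxy]propanoic acid
Product: 11 3-[(tert-butyldimethylsilyl)oxy]propanoic pivalic anhydride
Conditions: PivCl, Et3N, THF, −20 to 0 °C; Et3N·HCl filtered off under argon; the cold filtrate is divided into two equal portions and used at once (one for step 8, one for step 13)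
Reagents that add atoms: pivaloyl chloride, CC(C)(C)C(=O)Cl
Why: Mixed-anhydride activation: the triethylammonium carboxylate is acylated by the acid chloride, the silyl ether is stable to the amine-buffered medium, and one batch of the acyl donor serves both auxiliaries.

Step 8
Reactants: 11 3-[(tert-butyldimethylsilyl)oxy]propanoic pivalic anhydride; 12 (R)-4-benzyloxazolidin-2-one
Product: 13 (R)-4-benzyl-3-{3-[(tert-butyldimethylsilyl)oxy]propanoyl}oxazolidin-2-one
Conditions: 12, LiCl, Et3N, THF, −20 °C to rt
Reagents that add atoms: none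
Why: N-Acylation of the oxazolidinone by the mixed pivalic anhydride, whose less hindered carbonyl is attacked by the auxiliary activated by LiCl and triethylamine.

Step 9
Reactants: 9 tert-butyl (2E,4E,7R)-3,5,7-trimethyl-12-oxododeca-2,4-dienoate; 13 (R)-4-benzyl-3-{3-[(tert-butyldimethylsilyl)oxy]propanoyl}oxazolidin-2-one
Product: 15 (4R)-4-benzyl-3-[(2R,3S,8R,10E,12E)-14-tert-butoxy-2-{[(tert-butyldimethylsilyl)oxy]methyl}-3-hydroxy-8,10,12-trimethyl-14-oxotetradeca-10,12-dienoyl]oxazolidin-2-one, via boron enolate 14 (not isolated)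
Conditions: 13, Bu2BOTf, i-Pr2NEt, CH2Cl2, 0 °C; then 9, −78 to 0 °C; then pH 7 buffer, MeOH, H2O2, 0 °C
Reagents that add atoms: none
Why: Evans syn-aldol reaction: the Z boron enolate reacts through a chair Zimmerman–Traxler transition state (syn relationship) on the enolate face away from the benzyl group of the (R)-auxiliary, which should set C2 as R and C3 as S.

Step 10
Reactants: 15 the (2R,3S) syn-aldol imide
Product: 16 (2R,3S,8R,10E,12E)-14-tert-butoxy-2-{[(tert-butyldimethylsilyl)oxy]methyl}-3-hydroxy-8,10,12-trimethyl-14-oxotetradeca-10,12-dienoic acid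
Conditions: LiOH, H2O2, THF/H2O, 0 °C; then Na2SO3; then dilute HCl to pH 3–4, 0 °C
Reagents that add atoms: hydrogen peroxide (as LiOOH), OO
Why: Hydroperoxide cleavage of the N-acyl oxazolidinone: the hydroperoxide anion attacks the exocyclic carbonyl selectively and is too weakly basic to epimerise C2, cause retro-aldol cleavage or saponify the hindered conjugated tert-butyl ester.

Step 11
Reactants: 16 the (2R,3S) syn hydroxy acid
Product: 18 tert-butyl (2E,4E,7R)-11-[(2R,3R)-3-{[(tert-butyldimethylsilyl)oxy]methyl}-4-oxooxetan-2-yl]-3,5,7-trimethylundeca-2,4-dienoate, via oxyphosphonium carboxylate 17 (not isolated)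
Conditions: PPh3, DIAD, THF, −78 °C (betaine preformed); slow addition of 16, −78 to 0 °C
Reagents that add atoms: none
Why: Mitsunobu lactonization by hydroxyl-group activation: the PPh3–DIAD betaine is protonated by the carboxylic acid and passes phosphorus to the C3 hydroxyl, so zwitterion 17 carries a carboxylate next to an alkoxytriphenylphosphonium leaving group. The carboxylate oxygen then attacks the carbinol carbon from the side opposite to the departing Ph3P=O (intramolecular SN2), which forms the bond between ring oxygen O1 and ring carbon C4 of the oxetan-2-one; the closest known reaction type is the Mitsunobu β-lactonization of β-hydroxy acids with inversion. The single ring closes in the 4-exo-tet mode. No new stereocentre is created: C4 is set stereospecifically by inversion of the aldol carbinol (3S in 16 becomes R at C4) and C3 is untouched, so the syn diad becomes the trans lactone, whose substituents are already anti in the reactive conformer that places the carboxylate anti-periplanar to the leaving group. The step needs hydroxyl activation to win over carboxyl activation (which would close with retention to the cis lactone) and substitution to win over decarboxylative anti-elimination; the preformed betaine at low temperature, a carbinol carbon that carries only alkyl groups and so stabilises no positive charge, and the absence of any other free hydroxyl or carboxyl group (silyl ether, tert-butyl ester) should secure this.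

Step 12
Reactants: 18 the (2R,3R) β-lactone tert-butyl ester
Product: 20 (2E,4E,7R)-11-[(2R,3R)-3-{[(tert-butyldimethylsilyl)oxy]methyl}-4-oxooxetan-2-yl]-3,5,7-trimethylundeca-2,4-dienoic acid, via trimethylsilyl ester 19 (not isolated)
Conditions: TMSOTf, 2,6-lutidine, CH2Cl2, 0 °C; then pH 5 aqueous buffer
Reagents that add atoms: none
Why: Silyl-triflate-mediated tert-butyl ester cleavage: O-silylation of the ester carbonyl expels isobutene and the trimethylsilyl ester is hydrolysed on work-up, under buffered non-nucleophilic conditions that should spare the β-lactone and the primary silyl ether.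

Step 13
Reactants: 11 3-[(tert-butyldimethylsilyl)oxy]propanoic pivalic anhydride; 21 (S)-4-benzyloxazolidin-2-one
Product: 22 (S)-4-benzyl-3-{3-[(tert-butyldimethylsilyl)oxy]propanoyl}oxazolidin-2-one
Conditions: 21, LiCl, Et3N, THF, −20 °C to rt
Reagents that add atoms: none
Why: The same N-acylation by the mixed pivalic anhydride as in step 8, run on the second portion of 11 with the mirror-image auxiliary.

Step 14
Reactants: 9 tert-butyl (2E,4E,7R)-3,5,7-trimethyl-12-oxododeca-2,4-dienoate; 22 (S)-4-benzyl-3-{3-[(tert-butyldimethylsilyl)oxy]propanoyl}oxazolidin-2-one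
Product: 24 (4S)-4-benzyl-3-[(2S,3R,8R,10E,12E)-14-tert-butoxy-2-{[(tert-butyldimethylsilyl)oxy]methyl}-3-hydroxy-8,10,12-trimethyl-14-oxotetradeca-10,12-dienoyl]oxazolidin-2-one, via boron enolate 23 (not isolated)
Conditions: 22, Bu2BOTf, i-Pr2NEt, CH2Cl2, 0 °C; then 9, −78 to 0 °C; then pH 7 buffer, MeOH, H2O2, 0 °C
Reagents that add atoms: none
Why: Evans syn-aldol reaction under auxiliary control (Z boron enolate, chair transition state), the (S)-auxiliary now directing the aldehyde to the opposite enolate face so that C2 should be S and C3 R, the remote C8 centre having no influence.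

Step 15
Reactants: 24 the (2S,3R) syn-aldol imide
Product: 25 (2S,3R,8R,10E,12E)-14-tert-butoxy-2-{[(tert-butyldimethylsilyl)oxy]methyl}-3-hydroxy-8,10,12-trimethyl-14-oxotetradeca-10,12-dienoic acid
Conditions: LiOH, H2O2, THF/H2O, 0 °C; then Na2SO3; then dilute HCl to pH 3–4, 0 °C
Reagents that add atoms: hydrogen peroxide (as LiOOH), OO
Why: Hydroperoxide cleavage of the N-acyl oxazolidinone at the exocyclic carbonyl, as in step 10, without epimerisation.

Step 16
Reactants: 25 the (2S,3R) syn hydroxy acid
Product: 27 tert-butyl (2E,4E,7R)-11-[(2S,3S)-3-{[(tert-butyldimethylsilyl)oxy]methyl}-4-oxooxetan-2-yl]-3,5,7-trimethylundeca-2,4-dienoate, via oxyphosphonium carboxylate 26 (not isolated)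
Conditions: PPh3, DIAD, THF, −78 °C (betaine preformed); slow addition of 25, −78 to 0 °C
Reagents that add atoms: none
Why: The same Mitsunobu lactonization by hydroxyl activation as in step 11 (4-exo-tet, SN2 inversion of the 3R carbinol), used here to build a temporary trans β-lactone whose only purpose is to invert the carbinol of the syn aldol.

Step 17
Reactants: 27 the (2S,3S) β-lactone tert-butyl ester
Product: 28 14-tert-butyl 1-(4-methoxybenzyl) (2S,3S,8R,10E,12E)-2-{[(tert-butyldimethylsilyl)oxy]methyl}-3-hydroxy-8,10,12-trimethyltetradeca-10,12-dienedioate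
Conditions: 4-methoxybenzyl alcohol, n-BuLi, THF, −78 to −40 °C; AcOH quench
Reagents that add atoms: 4-methoxybenzyl alcohol, COc1ccc(CO)cc1
Why: Alkoxide alcoholysis of the strained β-lactone at the acyl carbon (acyl–oxygen cleavage) breaks no bond to a stereocentre, so the trans lactone should open with retention to the anti (2S,3S) β-hydroxy ester, the hindered conjugated tert-butyl ester being inert at low temperature.

Step 18
Reactants: 20 the O-silylated lactone dienoic acid; 28 the anti (2S,3S) β-hydroxy diester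
Product: 29 14-tert-butyl 1-(4-methoxybenzyl) (2S,3S,8R,10E,12E)-2-{[(tert-butyldimethylsilyl)oxy]methyl}-8,10,12-trimethyl-3-({(2E,4E,7R)-11-[(2R,3R)-3-{[(tert-butyldimethylsilyl)oxy]methyl}-4-oxooxetan-2-yl]-3,5,7-trimethylundeca-2,4-dienoyl}oxy)tetradeca-10,12-dienedioate
Conditions: DCC, DMAP (cat.), CH2Cl2, 0 °C to rt
Reagents that add atoms: none
Why: Steglich esterification: the O-acylisourea and acylpyridinium forms of the dienoic acid acylate the only free hydroxyl, under neutral conditions that trans-disubstituted β-lactones are known to tolerate.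

Step 19
Reactants: 29 the fully protected diester
Product: 30 target
Conditions: CF3CO2H/CH2Cl2/H2O, anisole, 0 °C to rt
Reagents that add atoms: none
Why: Global acidolysis: the tert-butyl and 4-methoxybenzyl esters cleave by alkyl–oxygen heterolysis (cations removed as isobutene and by anisole) and the primary silyl ethers are hydrolysed by the aqueous acid, while the β-lactone, the dienoates and the β-acyloxy acid, which would eliminate or suffer acyl migration under base, should be stable to non-nucleophilic acid.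

Compound list
1 | (R)-citronellal, (3R)-3,7-dimethyloct-6-enal | O=CC[C@H](C)CCC=C(C)C | starting material
2 | (4R)-4,8-dimethylnon-7-en-1-yne | C#CC[C@H](C)CCC=C(C)C | intermediate
3 | dimethyl[(1E,4R)-2,4,8-trimethylnona-1,7-dien-1-yl]alane (not isolated) | C[Al](C)/C=C(\C)C[C@H](C)CCC=C(C)C | intermediate
4 | (1E,4R)-1-iodo-2,4,8-trimethylnona-1,7-diene | I/C=C(\C)C[C@H](C)CCC=C(C)C | intermediate
5 | tert-butyl but-2-ynoate | CC#CC(=O)OC(C)(C)C | starting material
6 | tert-butyl (2Z)-3-(4,4,5,5-tetramethyl-1,3,2-dioxaborolan-2-yl)but-2-enoate | CC(=C\C(=O)OC(C)(C)C)/B1OC(C)(C)C(C)(C)O1 | intermediate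
7 | tert-butyl (2E,4E,7R)-3,5,7,11-tetramethyldodeca-2,4,10-trienoate | CC(=C\C(=O)OC(C)(C)C)/C=C(\C)C[C@H](C)CCC=C(C)C | intermediate
8 | tert-butyl (2E,4E,7R,10E)-3,5,7-trimethyl-12-oxododeca-2,4,10-trienoate | CC(=C\C(=O)OC(C)(C)C)/C=C(\C)C[C@H](C)CC/C=C/C=O | intermediate
9 | tert-butyl (2E,4E,7R)-3,5,7-trimethyl-12-oxododeca-2,4-dienoate | CC(=C\C(=O)OC(C)(C)C)/C=C(\C)C[C@H](C)CCCCC=O | intermediate
10 | 3-[(tert-butyldimethylsilyl)oxy]propanoic acid | CC(C)(C)[Si](C)(C)OCCC(=O)O | starting material
11 | 3-[(tert-butyldimethylsilyl)oxy]propanoic pivalic anhydride (used as a filtered solution) | CC(C)(C)[Si](C)(C)OCCC(=O)OC(=O)C(C)(C)C | intermediate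
12 | (R)-4-benzyloxazolidin-2-one | O=C1N[C@H](Cc2ccccc2)CO1 | starting material
13 | (R)-4-benzyl-3-{3-[(tert-butyldimethylsilyl)oxy]propanoyl}oxazolidin-2-one | CC(C)(C)[Si](C)(C)OCCC(=O)N1[C@H](Cc2ccccc2)COC1=O | intermediate
14 | dibutylboron Z enolate of 13 (not isolated) | CCCCB(CCCC)O/C(=C\CO[Si](C)(C)C(C)(C)C)N1[C@H](Cc2ccccc2)COC1=O | intermediate
15 | (4R)-4-benzyl-3-[(2R,3S,8R,10E,12E)-14-tert-butoxy-2-{[(tert-butyldimethylsilyl)oxy]methyl}-3-hydroxy-8,10,12-trimethyl-14-oxotetradeca-10,12-dienoyl]oxazolidin-2-one | CC(=C\C(=O)OC(C)(C)C)/C=C(\C)C[C@H](C)CCCC[C@H](O)[C@@H](CO[Si](C)(C)C(C)(C)C)C(=O)N1[C@H](Cc2ccccc2)COC1=O | intermediate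
16 | (2R,3S,8R,10E,12E)-14-tert-butoxy-2-{[(tert-butyldimethylsilyl)oxy]methyl}-3-hydroxy-8,10,12-trimethyl-14-oxotetradeca-10,12-dienoic acid | CC(=C\C(=O)OC(C)(C)C)/C=C(\C)C[C@H](C)CCCC[C@H](O)[C@@H](CO[Si](C)(C)C(C)(C)C)C(=O)O | intermediate
17 | 3-(triphenylphosphoniooxy) carboxylate zwitterion of 16 (not isolated) | CC(=C\C(=O)OC(C)(C)C)/C=C(\C)C[C@H](C)CCCC[C@H](O[P+](c1ccccc1)(c1ccccc1)c1ccccc1)[C@@H](CO[Si](C)(C)C(C)(C)C)C(=O)[O-] | intermediate
18 | tert-butyl (2E,4E,7R)-11-[(2R,3R)-3-{[(tert-butyldimethylsilyl)oxy]methyl}-4-oxooxetan-2-yl]-3,5,7-trimethylundeca-2,4-dienoate | CC(=C\C(=O)OC(C)(C)C)/C=C(\C)C[C@H](C)CCCC[C@H]1OC(=O)[C@@H]1CO[Si](C)(C)C(C)(C)C | intermediate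
19 | trimethylsilyl ester of 20 (not isolated) | CC(=C\C(=O)O[Si](C)(C)C)/C=C(\C)C[C@H](C)CCCC[C@H]1OC(=O)[C@@H]1CO[Si](C)(C)C(C)(C)C | intermediate
20 | (2E,4E,7R)-11-[(2R,3R)-3-{[(tert-butyldimethylsilyl)oxy]methyl}-4-oxooxetan-2-yl]-3,5,7-trimethylundeca-2,4-dienoic acid | CC(=C\C(=O)O)/C=C(\C)C[C@H](C)CCCC[C@H]1OC(=O)[C@@H]1CO[Si](C)(C)C(C)(C)C | intermediate
21 | (S)-4-benzyloxazolidin-2-one | O=C1N[C@@H](Cc2ccccc2)CO1 | starting material
22 | (S)-4-benzyl-3-{3-[(tert-butyldimethylsilyl)oxy]propanoyl}oxazolidin-2-one | CC(C)(C)[Si](C)(C)OCCC(=O)N1[C@@H](Cc2ccccc2)COC1=O | intermediate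
23 | dibutylboron Z enolate of 22 (not isolated) | CCCCB(CCCC)O/C(=C\CO[Si](C)(C)C(C)(C)C)N1[C@@H](Cc2ccccc2)COC1=O | intermediate
24 | (4S)-4-benzyl-3-[(2S,3R,8R,10E,12E)-14-tert-butoxy-2-{[(tert-butyldimethylsilyl)oxy]methyl}-3-hydroxy-8,10,12-trimethyl-14-oxotetradeca-10,12-dienoyl]oxazolidin-2-one | CC(=C\C(=O)OC(C)(C)C)/C=C(\C)C[C@H](C)CCCC[C@@H](O)[C@H](CO[Si](C)(C)C(C)(C)C)C(=O)N1[C@@H](Cc2ccccc2)COC1=O | intermediate
25 | (2S,3R,8R,10E,12E)-14-tert-butoxy-2-{[(tert-butyldimethylsilyl)oxy]methyl}-3-hydroxy-8,10,12-trimethyl-14-oxotetradeca-10,12-dienoic acid | CC(=C\C(=O)OC(C)(C)C)/C=C(\C)C[C@H](C)CCCC[C@@H](O)[C@H](CO[Si](C)(C)C(C)(C)C)C(=O)O | intermediate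
26 | 3-(triphenylphosphoniooxy) carboxylate zwitterion of 25 (not isolated) | CC(=C\C(=O)OC(C)(C)C)/C=C(\C)C[C@H](C)CCCC[C@@H](O[P+](c1ccccc1)(c1ccccc1)c1ccccc1)[C@H](CO[Si](C)(C)C(C)(C)C)C(=O)[O-] | intermediate
27 | tert-butyl (2E,4E,7R)-11-[(2S,3S)-3-{[(tert-butyldimethylsilyl)oxy]methyl}-4-oxooxetan-2-yl]-3,5,7-trimethylundeca-2,4-dienoate | CC(=C\C(=O)OC(C)(C)C)/C=C(\C)C[C@H](C)CCCC[C@@H]1OC(=O)[C@H]1CO[Si](C)(C)C(C)(C)C | intermediate
28 | 14-tert-butyl 1-(4-methoxybenzyl) (2S,3S,8R,10E,12E)-2-{[(tert-butyldimethylsilyl)oxy]methyl}-3-hydroxy-8,10,12-trimethyltetradeca-10,12-dienedioate | CC(=C\C(=O)OC(C)(C)C)/C=C(\C)C[C@H](C)CCCC[C@H](O)[C@H](CO[Si](C)(C)C(C)(C)C)C(=O)OCc1ccc(OC)cc1 | intermediate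
29 | fully protected derivative of the target (28 acylated at O3 by 20; tert-butyl and 4-methoxybenzyl esters, two silyl ethers) | CC(=C\C(=O)OC(C)(C)C)/C=C(\C)C[C@H](C)CCCC[C@H](OC(=O)/C=C(C)/C=C(\C)C[C@H](C)CCCC[C@H]1OC(=O)[C@@H]1CO[Si](C)(C)C(C)(C)C)[C@H](CO[Si](C)(C)C(C)(C)C)C(=O)OCc1ccc(OC)cc1 | intermediate
30 | target | CC(=C\C(=O)O)/C=C(\C)C[C@H](C)CCCC[C@H](OC(=O)/C=C(C)/C=C(\C)C[C@H](C)CCCC[C@H]1OC(=O)[C@@H]1CO)[C@H](CO)C(=O)O | target

Total step count: 19.
Longest linear sequence: 11 steps from (R)-citronellal (steps 1, 2, 4, 5, 6, 9, 10, 11, 12, 18, 19; the other branch through steps 14 to 17 is equally long).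

Steps most likely to fail

Step 11 (key lactonization; step 16 runs the same reaction on the mirror-image diad and shares the risk). After hydroxyl activation the oxyphosphonium carboxylate may fragment by decarboxylative anti-elimination to an allylic silyl ether instead of closing, or the carboxyl group may be activated first and close with retention. The fallback installs the leaving group before the carboxylate is set free. It sets out from 15: mesyl chloride and pyridine in CH2Cl2 at 0 °C should give the (4R)-4-benzyl-3-[(2R,3S)-3-(methanesulfonyloxy)acyl]oxazolidin-2-one F1. LiOH/H2O2 in THF/H2O at 0 °C followed by Na2SO3 removes the auxiliary to give the (2R,3S)-3-(methanesulfonyloxy) acid F2. Stirring F2 with NaHCO3 in H2O/CH2Cl2 at rt lets the carboxylate displace the poorer sulfonate leaving group (4-exo-tet, inversion), the lactone being extracted into the organic phase as it forms. The fallback comes back to the route at 18.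

Step 18 (esterification). Acyl transfer to the hindered secondary alcohol may be slow; the activated 3-methyl dienoic acid may then isomerise or deconjugate through a vinylketene, and DMAP may induce β-elimination of the newly formed β-acyloxy ester. The fallback makes the acid the nucleophile and inverts the carbinol instead. It sets out from 25: 4-methoxybenzyl chloride and KHCO3 in DMF at rt alkylate the carboxylate to the 14-tert-butyl 1-(4-methoxybenzyl) (2S,3R,8R,10E,12E)-2-{[(tert-butyldimethylsilyl)oxy]methyl}-3-hydroxy-8,10,12-trimethyltetradeca-10,12-dienedioate F3. A Mitsunobu esterification of F3 with acid 20 (PPh3, DIAD, toluene, 0 °C) should then displace the activated 3R hydroxyl with inversion, which comes back to the route at 29; steps 16 and 17 are then not needed.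

Step 17 (lactone alcoholysis). The lithium alkoxide formed on ring opening may trigger migration of the silyl group from the primary oxygen or β-elimination, or the transesterification may stall at low temperature. The fallback separates ring opening from ester formation. It sets out from 27: LiOH in THF/H2O at 0 °C hydrolyses the lactone by acyl–oxygen cleavage to the (2S,3S,8R,10E,12E)-14-tert-butoxy-2-{[(tert-butyldimethylsilyl)oxy]methyl}-3-hydroxy-8,10,12-trimethyl-14-oxotetradeca-10,12-dienoic acid F4. Alkylation of its carboxylate with 4-methoxybenzyl chloride and KHCO3 in DMF at rt comes back to the route at 28.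

Further compounds
F1 | step 11 | (4R)-4-benzyl-3-[(2R,3S,8R,10E,12E)-14-tert-butoxy-2-{[(tert-butyldimethylsilyl)oxy]methyl}-3-(methanesulfonyloxy)-8,10,12-trimethyl-14-oxotetradeca-10,12-dienoyl]oxazolidin-2-one | CC(=C\C(=O)OC(C)(C)C)/C=C(\C)C[C@H](C)CCCC[C@H](OS(C)(=O)=O)[C@@H](CO[Si](C)(C)C(C)(C)C)C(=O)N1[C@H](Cc2ccccc2)COC1=O
F2 | step 11 | (2R,3S,8R,10E,12E)-14-tert-butoxy-2-{[(tert-butyldimethylsilyl)oxy]methyl}-3-(methanesulfonyloxy)-8,10,12-trimethyl-14-oxotetradeca-10,12-dienoic acid | CC(=C\C(=O)OC(C)(C)C)/C=C(\C)C[C@H](C)CCCC[C@H](OS(C)(=O)=O)[C@@H](CO[Si](C)(C)C(C)(C)C)C(=O)O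
F3 | step 18 | 14-tert-butyl 1-(4-methoxybenzyl) (2S,3R,8R,10E,12E)-2-{[(tert-butyldimethylsilyl)oxy]methyl}-3-hydroxy-8,10,12-trimethyltetradeca-10,12-dienedioate | CC(=C\C(=O)OC(C)(C)C)/C=C(\C)C[C@H](C)CCCC[C@@H](O)[C@H](CO[Si](C)(C)C(C)(C)C)C(=O)OCc1ccc(OC)cc1
F4 | step 17 | (2S,3S,8R,10E,12E)-14-tert-butoxy-2-{[(tert-butyldimethylsilyl)oxy]methyl}-3-hydroxy-8,10,12-trimethyl-14-oxotetradeca-10,12-dienoic acid | CC(=C\C(=O)OC(C)(C)C)/C=C(\C)C[C@H](C)CCCC[C@H](O)[C@H](CO[Si](C)(C)C(C)(C)C)C(=O)O
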